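**Retrosynthetic overview**
1. Target 32 comes from β-keto ester 29 by ester removal: the C3 methoxycarbonyl group is a traceless activator and the C4 acid travels as its tert-butyl ester.
2. Key disconnection: cyclopentanone ring B is cut at C2–C3 and C1–C7a, giving a cyclohexenyl 1-propynyl ether (oxygen on C6, C7=C7a alkene) that carries an ester enolate at C3; forward, a [3,3] shift is followed by ketene capture.
3. Enabling feature: in ring A the C6=C7 double bond is allylic to the ring-fusion carbon C7a, so C6–C7–C7a is an allyl unit on which an oxygen at C6 can deliver C1 to C7a suprafacially, while the ring B carbonyl C2, flanked by C1 and C3, emerges as a ketene carbon.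
4. The C3a side chain comes from an earlier suprafacial Johnson–Claisen shift from a C7 tertiary allylic alcohol (epoxide/selenoxide transposition); the styryl group comes from the C5 carboxyl carbon.
5. Ring A, with the vicinal quaternary carbons C4/C5, is formed first by a Diels–Alder reaction of 3,4-diethylfuran-2,5-dione with a 1-silyloxy-2-methyldiene (resolution at the half-ester stage); ring B is formed last.

Key step: step 15

Locants in the Why lines are those of the target (C1 CHMe, C2 C=O, C3 CHEt, C3a, C4 C(Et)CO2H, C5 C(Et)(styryl), C6 =CH, C7 =CMe, C7a; ring A is the six-membered ring, ring B the cyclopentanone). β is the face of ring A that carries the C4 carboxyl carbon and the C5 styryl carbon; α is the face of the two ethyl groups.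

The enantiomer of 1-phenylethan-1-amine that gives the less soluble salt with the required enantiomer of acid 8 is used in step 6.

**Route**

Step 1
Reactants: 1 hex-3-yne
Product: 3 3,4-diethylfuran-2,5-dione, via magnesium diethylmaleate 2 (not isolated)
Conditions: Ni(acac)2 (cat.), 2,2'-bipyridine, Zn, MgBr2, CO2 (1 atm), DMF, rt; then aq. HCl
Reagents that add atoms: carbon dioxide, O=C=O
Why: Nickel-catalysed reductive double carboxylation of an internal alkyne (zinc as terminal reductant) should deliver the cis-dicarboxylate 2, which closes to the anhydride on acidification because a 2,3-dialkylmaleic acid dehydrates spontaneously; no stereocentre is formed.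

Step 2
Reactants: 4 (2E)-2-methylbut-2-enal
Product: 5 tert-butyl(dimethyl){[(1E)-2-methylbuta-1,3-dien-1-yl]oxy}silane
Conditions: t-BuMe2SiOTf, Et3N, Et2O, 0 °C to rt
Reagents that add atoms: tert-butyldimethylsilyl trifluoromethanesulfonate, CC(C)(C)[Si](C)(C)OS(=O)(=O)C(F)(F)F
Why: Soft enolisation (O-silylation of the enal, then γ-deprotonation by the amine) should give the silyl dienol ether, the 1E isomer predominating and being the only one that reaches the s-cis conformation needed in step 3; no stereocentre is formed.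

Step 3
Reactants: 3 3,4-diethylfuran-2,5-dione; 5 tert-butyl(dimethyl){[(1E)-2-methylbuta-1,3-dien-1-yl]oxy}silane
Product: 6 rac-4-[(tert-butyldimethylsilyl)oxy]-3a,7a-diethyl-5-methyl-3a,4,7,7a-tetrahydro-2-benzofuran-1,3-dione
Conditions: toluene, BHT (cat.), 130 °C, sealed tube, excess 5
Reagents that add atoms: none
Why: A thermal Diels–Alder reaction of the electron-rich 1-silyloxydiene with the symmetrical (regiochemically silent) dialkylmaleic anhydride should form ring A, suprafacial addition fixing the cis relation of the new quaternary carbons C4/C5 and the endo transition state (anhydride under the diene, ethyl groups away from the C7 methyl) placing the C6 silyloxy group cis to the anhydride; the product is racemic.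

Step 4
Reactants: 6 rac-4-[(tert-butyldimethylsilyl)oxy]-3a,7a-diethyl-5-methyl-3a,4,7,7a-tetrahydro-2-benzofuran-1,3-dione
Product: 7 rac-4-[(tert-butyldimethylsilyl)oxy]-3a,7a-diethyl-5-methyl-5,6-epoxyhexahydro-2-benzofuran-1,3-dione
Conditions: mCPBA, NaHCO3, CH2Cl2, 0 °C
Reagents that add atoms: 3-chloroperoxybenzoic acid, OOC(=O)c1cccc(Cl)c1
Why: Peracid (Prilezhaev) epoxidation of the only alkene should occur on the convex α face, anti to the folded cis-fused anhydride ring and to the allylic silyloxy group, giving the α-oxirane at C7/C7a.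

Step 5
Reactants: 7 rac-4-[(tert-butyldimethylsilyl)oxy]-3a,7a-diethyl-5-methyl-5,6-epoxyhexahydro-2-benzofuran-1,3-dione
Product: 8 rac-4-(tert-butoxycarbonyl)-2-[(tert-butyldimethylsilyl)oxy]-3,4-diethyl-1-methyl-7-oxabicyclo[4.1.0]heptane-3-carboxylic acid
Conditions: KOt-Bu (1.05 equiv), THF, −40 to 0 °C; cold aq. NaH2PO4 buffer, used at once
Reagents that add atoms: potassium tert-butoxide, CC(C)(C)[O-].[K+]
Why: Alcoholysis of the cyclic anhydride by tert-butoxide should occur at the less hindered carbonyl (on C4, next to the C3a methylene) and not at the carbonyl on C5, which is shielded by the adjacent cis C6 silyloxy group, so the future C4 carboxyl is protected as a bulky ester and the C5 carboxyl is left free; no stereocentre changes.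

Step 6
Reactants: 8 rac-4-(tert-butoxycarbonyl)-2-[(tert-butyldimethylsilyl)oxy]-3,4-diethyl-1-methyl-7-oxabicyclo[4.1.0]heptane-3-carboxylic acid; 9 1-phenylethan-1-amine (whichever enantiomer delivers 10 as the less soluble salt)
Product: 10 1-phenylethan-1-aminium salt of the required enantiomer of 8
Conditions: EtOAc/heptane, crystallisation, recrystallisation
Reagents that add atoms: none
Why: Classical resolution, in which the diastereomeric ammonium carboxylates differ in solubility and the less soluble salt of the required enantiomer is brought to purity by recrystallisation (absolute configuration to be checked by X-ray analysis of the salt).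

Step 7
Reactants: 10 1-phenylethan-1-aminium salt of the required enantiomer of 8
Product: 12 tert-butyl 5-[(tert-butyldimethylsilyl)oxy]-3,4-diethyl-4-(hydroxymethyl)-6-methyl-7-oxabicyclo[4.1.0]heptane-3-carboxylate, via free acid 11 (not isolated)
Conditions: cold aq. NaH2PO4/EtOAc partition; then BH3·SMe2, THF, 0 °C to rt; MeOH quench
Reagents that add atoms: none
Why: Borane reduces the free carboxylic acid (through its acyloxyborane) much faster than the hindered tert-butyl ester, the epoxide or the silyl ether, so only the C5 carboxyl carbon should be taken to the primary alcohol, which is oxidised at once in step 8; no stereocentre changes.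

Step 8
Reactants: 12 tert-butyl 5-[(tert-butyldimethylsilyl)oxy]-3,4-diethyl-4-(hydroxymethyl)-6-methyl-7-oxabicyclo[4.1.0]heptane-3-carboxylate
Product: 13 tert-butyl 5-[(tert-butyldimethylsilyl)oxy]-3,4-diethyl-4-formyl-6-methyl-7-oxabicyclo[4.1.0]heptane-3-carboxylate
Conditions: Dess–Martin periodinane, NaHCO3, CH2Cl2, 0 °C to rt
Reagents that add atoms: none
Why: Dess–Martin oxidation under bicarbonate buffer should convert the neopentyl primary alcohol into the non-enolisable aldehyde without opening the acid-sensitive epoxide.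

Step 9
Reactants: 13 tert-butyl 5-[(tert-butyldimethylsilyl)oxy]-3,4-diethyl-4-formyl-6-methyl-7-oxabicyclo[4.1.0]heptane-3-carboxylate; 14 diethyl benzylphosphonate
Product: 15 tert-butyl 5-[(tert-butyldimethylsilyl)oxy]-3,4-diethyl-6-methyl-4-[(E)-2-phenylethenyl]-7-oxabicyclo[4.1.0]heptane-3-carboxylate
Conditions: KOt-Bu, THF, 0 °C to rt
Reagents that add atoms: none
Why: Horner–Wadsworth–Emmons olefination with the semi-stabilised benzylphosphonate anion should give the styrene with E geometry because reversible addition funnels through the anti oxaphosphetane; the quaternary C5 centre is not affected.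

Step 10
Reactants: 15 tert-butyl 5-[(tert-butyldimethylsilyl)oxy]-3,4-diethyl-6-methyl-4-[(E)-2-phenylethenyl]-7-oxabicyclo[4.1.0]heptane-3-carboxylate
Product: 18 tert-butyl 5-[(tert-butyldimethylsilyl)oxy]-1,6-diethyl-4-hydroxy-4-methyl-6-[(E)-2-phenylethenyl]cyclohex-2-ene-1-carboxylate, via hydroxy selenide 16 (not isolated), via selenoxide 17 (not isolated)
Conditions: (PhSe)2, NaBH4, EtOH, 70 °C; then THF, 30% H2O2, pyridine, 0 °C to rt
Reagents that add atoms: none
Why: Phenylselenide anion should open the epoxide in trans-diaxial fashion at the less substituted carbon C7a, and the selenoxide then undergoes syn-elimination, which can only run towards C3a because C7 carries no hydrogen, so the alkene is transposed to C3a=C7a and the tertiary C7 hydroxyl keeps the α configuration of the oxirane oxygen.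

Step 11
Reactants: 18 tert-butyl 5-[(tert-butyldimethylsilyl)oxy]-1,6-diethyl-4-hydroxy-4-methyl-6-[(E)-2-phenylethenyl]cyclohex-2-ene-1-carboxylate; 19 1,1,1-trimethoxybutane
Product: 21 tert-butyl 5-[(tert-butyldimethylsilyl)oxy]-1,6-diethyl-2-(1-methoxy-1-oxobutan-2-yl)-4-methyl-6-[(E)-2-phenylethenyl]cyclohex-3-ene-1-carboxylate, via ketene acetal 20 (not isolated)
Conditions: EtCO2H (cat.), xylene, 140 °C, MeOH distilled off
Reagents that add atoms: none
Why: In this orthoester Johnson–Claisen rearrangement, acid-catalysed exchange gives the mixed ketene acetal, whose suprafacial [3,3] shift through a chair transition state (C7–O pseudoaxial) should form C3–C3a on the α face, transfer the C7 configuration to C3a (H-3a β), return the alkene to C7=C7a and install the ester-activated C3 carbon as an inconsequential epimer mixture.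

Step 12
Reactants: 21 tert-butyl 5-[(tert-butyldimethylsilyl)oxy]-1,6-diethyl-2-(1-methoxy-1-oxobutan-2-yl)-4-methyl-6-[(E)-2-phenylethenyl]cyclohex-3-ene-1-carboxylate
Product: 22 tert-butyl 1,6-diethyl-5-hydroxy-2-(1-methoxy-1-oxobutan-2-yl)-4-methyl-6-[(E)-2-phenylethenyl]cyclohex-3-ene-1-carboxylate
Conditions: Bu4NF, AcOH, THF, rt to 40 °C
Reagents that add atoms: none
Why: Fluoride-induced desilylation under acetic acid buffering should free the C6 allylic alcohol, the bulky tert-butyl ester on quaternary C4 resisting lactonisation with the cis hydroxyl; no stereocentre changes.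

Step 13
Reactants: 22 tert-butyl 1,6-diethyl-5-hydroxy-2-(1-methoxy-1-oxobutan-2-yl)-4-methyl-6-[(E)-2-phenylethenyl]cyclohex-3-ene-1-carboxylate
Product: 23 tert-butyl 1,6-diethyl-2-(1-methoxy-1-oxobutan-2-yl)-4-methyl-5-(2-oxopropoxy)-6-[(E)-2-phenylethenyl]cyclohex-3-ene-1-carboxylate
Conditions: 1-diazopropan-2-one (slow addition), Rh2(OAc)4 (cat.), CH2Cl2, rt
Reagents that add atoms: 1-diazopropan-2-one, CC(=O)C=[N+]=[N-]
Why: Dirhodium-carbenoid O–H insertion should alkylate the hindered secondary alcohol under neutral conditions (with slow addition of the diazo ketone, insertion into O–H outruns cyclopropanation of the alkenes), giving the α-alkoxy ketone with retention at C6.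

Step 14
Reactants: 23 tert-butyl 1,6-diethyl-2-(1-methoxy-1-oxobutan-2-yl)-4-methyl-5-(2-oxopropoxy)-6-[(E)-2-phenylethenyl]cyclohex-3-ene-1-carboxylate
Product: 24 tert-butyl 1,6-diethyl-2-(1-methoxy-1-oxobutan-2-yl)-4-methyl-6-[(E)-2-phenylethenyl]-5-{[(1Z)-2-(trifluoromethanesulfonyloxy)prop-1-en-1-yl]oxy}cyclohex-3-ene-1-carboxylate
Conditions: LiN(SiMe3)2 (1.05 equiv), THF, −78 °C; PhNTf2, −78 to 0 °C
Reagents that add atoms: N-phenylbis(trifluoromethanesulfonimide), O=S(=O)(N(c1ccccc1)S(=O)(=O)C(F)(F)F)C(F)(F)F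
Why: Enolisation of the α-alkoxy ketone on the alkoxy-bearing methylene (the more acidic site, lithium chelated by the ether oxygen) followed by O-sulfonylation should give the Z enol triflate, the known first half of the two-step alkynyl ether synthesis from α-alkoxy ketones, while the far less acidic ester α-hydrogen at C3 stays untouched with one equivalent of base.

Step 15
Reactants: 24 tert-butyl 1,6-diethyl-2-(1-methoxy-1-oxobutan-2-yl)-4-methyl-6-[(E)-2-phenylethenyl]-5-{[(1Z)-2-(trifluoromethanesulfonyloxy)prop-1-en-1-yl]oxy}cyclohex-3-ene-1-carboxylate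
Product: 29 4-tert-butyl 3-methyl 3,4,5-triethyl-1,7-dimethyl-2-oxo-5-[(E)-2-phenylethenyl]-2,3,3a,4,5,7a-hexahydro-1H-indene-3,4-dicarboxylate, via ester enolate 25 (not isolated), via propynyl ether 26 (not isolated), via ketene 27 (not isolated), via ketone enolate 28 (not isolated)
Conditions: KN(SiMe3)2 (1.1 equiv), THF, −78 °C; then KOt-Bu (1.3 equiv), −78 to 0 °C; aq. NH4Cl
Reagents that add atoms: none
Why: Proposed new method: KN(SiMe3)2 first converts the C3 methyl ester into its potassium enolate 25 and KOt-Bu then eliminates triflate anti from the Z enol triflate to give the allyl 1-propynyl ether 26, which should undergo a [3,3]-sigmatropic (alkynyl ether Claisen) shift below 0 °C through a chair transition state with the C6–O bond pseudoaxial, forming C1–C7a, moving the ring double bond to C6=C7 and releasing the methylketene 27, whose sp carbon C2 is then C-acylated by the pendant ester enolate to close the cyclopentanone as ketone enolate 28. The closest known reaction types are the low-temperature rearrangement of allyl alkynyl ethers to allyl ketenes that are trapped by external nucleophiles and the rearrangement/intramolecular ketene capture of benzyl alkynyl ethers that gives 2-indanones; new here is capture of the ketene by a tethered ester enolate, itself the equivalent of the well-known C-acylation of enolates by ketenes. Ring B closes in a 5-exo-dig mode (C3 attacks the ketene carbon, the C=O π bond staying exocyclic), and ring A is untouched apart from the allylic transposition. C7a is set by suprafacial chirality transfer from the β C6–O bond, which puts C1 on the β face and H-7a α, anti to the pseudoaxial α side chain at C3a, so the ring fusion must be trans; C3 becomes quaternary and C1 forms as an epimer mixture, both being dealt with in step 16. The step needs elimination to the alkyne and not to the alkoxyallene, and intramolecular capture of the ketene ahead of tert-butoxide addition or dimerisation; the Z geometry of the triflate (H anti to OTf), the preformed enolate held within reach of the ketene carbon and the low temperature should secure this.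

Step 16
Reactants: 29 4-tert-butyl 3-methyl 3,4,5-triethyl-1,7-dimethyl-2-oxo-5-[(E)-2-phenylethenyl]-2,3,3a,4,5,7a-hexahydro-1H-indene-3,4-dicarboxylate
Product: 31 tert-butyl (1S,3S,3aR,4R,5S,7aR)-3,4,5-triethyl-1,7-dimethyl-2-oxo-5-[(E)-2-phenylethenyl]-2,3,3a,4,5,7a-hexahydro-1H-indene-4-carboxylate, via lithium keto carboxylate 30 (not isolated)
Conditions: LiCl, H2O, DMSO, 140 °C; then DBU (cat.), CH2Cl2, rt
Reagents that add atoms: none
Why: Krapcho demethoxycarbonylation (chloride SN2 at the methyl group, loss of CO2 from the β-keto carboxylate, protonation of the enolate) should remove the activating ester from C3, and base-mediated equilibration through the enolates should then set both ketone α-centres thermodynamically, ethyl at C3 and methyl at C1 each pseudoequatorial and trans to the neighbouring ring-fusion substituent, as in the target.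

Step 17
Reactants: 31 tert-butyl (1S,3S,3aR,4R,5S,7aR)-3,4,5-triethyl-1,7-dimethyl-2-oxo-5-[(E)-2-phenylethenyl]-2,3,3a,4,5,7a-hexahydro-1H-indene-4-carboxylate
Product: 32 (1S,3S,3aR,4R,5S,7aR)-3,4,5-triethyl-1,7-dimethyl-2-oxo-5-[(E)-2-phenylethenyl]-2,3,3a,4,5,7a-hexahydro-1H-indene-4-carboxylic acid
Conditions: CF3CO2H, CH2Cl2, 0 °C
Reagents that add atoms: none
Why: Acidolysis of the tert-butyl ester (E1 loss of isobutene) should unveil the C4 carboxylic acid under conditions that leave the ketone, the trisubstituted alkene and the styrene intact and do not disturb the thermodynamically set α-centres.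

**Compound list**

1 | hex-3-yne | CCC#CCC | starting material
2 | magnesium (2Z)-2,3-diethylbut-2-enedioate | [O-]C(=O)/C(CC)=C(/CC)C(=O)[O-].[Mg+2] | intermediate (not isolated)
3 | 3,4-diethylfuran-2,5-dione | CCC1=C(CC)C(=O)OC1=O | intermediate
4 | (2E)-2-methylbut-2-enal | C/C=C(\C)C=O | starting material
5 | tert-butyl(dimethyl){[(1E)-2-methylbuta-1,3-dien-1-yl]oxy}silane | C=C/C(C)=C/O[Si](C)(C)C(C)(C)C | intermediate
6 | rac-4-[(tert-butyldimethylsilyl)oxy]-3a,7a-diethyl-5-methyl-3a,4,7,7a-tetrahydro-2-benzofuran-1,3-dione (cis ring fusion; silyloxy cis to the anhydride ring; racemate, the enantiomer drawn is the one carried on) | CC1=CC[C@@]2(CC)C(=O)OC(=O)[C@@]2(CC)[C@H]1O[Si](C)(C)C(C)(C)C | intermediate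
7 | rac-4-[(tert-butyldimethylsilyl)oxy]-3a,7a-diethyl-5-methyl-5,6-epoxyhexahydro-2-benzofuran-1,3-dione (oxirane α, trans to anhydride ring and silyloxy group; racemate) | C[C@@]12O[C@@H]1C[C@@]3(CC)C(=O)OC(=O)[C@@]3(CC)[C@H]2O[Si](C)(C)C(C)(C)C | intermediate
8 | rac-4-(tert-butoxycarbonyl)-2-[(tert-butyldimethylsilyl)oxy]-3,4-diethyl-1-methyl-7-oxabicyclo[4.1.0]heptane-3-carboxylic acid (CO2H, CO2t-Bu and silyloxy β; oxirane α; racemate) | C[C@@]12O[C@@H]1C[C@@](CC)(C(=O)OC(C)(C)C)[C@@](CC)(C(=O)O)[C@H]2O[Si](C)(C)C(C)(C)C | intermediate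
9 | 1-phenylethan-1-amine (single enantiomer; hand of the amine not drawn here or in 10) | CC(N)c1ccccc1 | starting material
10 | 1-phenylethan-1-aminium salt of the required enantiomer of 8 | C[C@@]12O[C@@H]1C[C@@](CC)(C(=O)OC(C)(C)C)[C@@](CC)(C(=O)[O-])[C@H]2O[Si](C)(C)C(C)(C)C.CC([NH3+])c1ccccc1 | intermediate
11 | free acid of 10 (single enantiomer of 8) | C[C@@]12O[C@@H]1C[C@@](CC)(C(=O)OC(C)(C)C)[C@@](CC)(C(=O)O)[C@H]2O[Si](C)(C)C(C)(C)C | intermediate (not isolated)
12 | tert-butyl 5-[(tert-butyldimethylsilyl)oxy]-3,4-diethyl-4-(hydroxymethyl)-6-methyl-7-oxabicyclo[4.1.0]heptane-3-carboxylate (ester, CH2OH and silyloxy β; oxirane α) | C[C@@]12O[C@@H]1C[C@@](CC)(C(=O)OC(C)(C)C)[C@@](CC)(CO)[C@H]2O[Si](C)(C)C(C)(C)C | intermediate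
13 | tert-butyl 5-[(tert-butyldimethylsilyl)oxy]-3,4-diethyl-4-formyl-6-methyl-7-oxabicyclo[4.1.0]heptane-3-carboxylate (ester, CHO and silyloxy β; oxirane α) | C[C@@]12O[C@@H]1C[C@@](CC)(C(=O)OC(C)(C)C)[C@@](CC)(C=O)[C@H]2O[Si](C)(C)C(C)(C)C | intermediate
14 | diethyl benzylphosphonate | CCOP(=O)(Cc1ccccc1)OCC | starting material
15 | tert-butyl 5-[(tert-butyldimethylsilyl)oxy]-3,4-diethyl-6-methyl-4-[(E)-2-phenylethenyl]-7-oxabicyclo[4.1.0]heptane-3-carboxylate (ester, styryl and silyloxy β; oxirane α) | C[C@@]12O[C@@H]1C[C@@](CC)(C(=O)OC(C)(C)C)[C@@](CC)(/C=C/c3ccccc3)[C@H]2O[Si](C)(C)C(C)(C)C | intermediate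
16 | tert-butyl 5-[(tert-butyldimethylsilyl)oxy]-1,6-diethyl-4-hydroxy-4-methyl-3-(phenylselanyl)-6-[(E)-2-phenylethenyl]cyclohexane-1-carboxylate (4-OH α, 3-SePh β) | C[C@@]1(O)[C@@H]([Se]c2ccccc2)C[C@@](CC)(C(=O)OC(C)(C)C)[C@@](CC)(/C=C/c2ccccc2)[C@H]1O[Si](C)(C)C(C)(C)C | intermediate (not isolated)
17 | selenoxide of 16 | C[C@@]1(O)[C@@H]([Se](=O)c2ccccc2)C[C@@](CC)(C(=O)OC(C)(C)C)[C@@](CC)(/C=C/c2ccccc2)[C@H]1O[Si](C)(C)C(C)(C)C | intermediate (not isolated)
18 | tert-butyl 5-[(tert-butyldimethylsilyl)oxy]-1,6-diethyl-4-hydroxy-4-methyl-6-[(E)-2-phenylethenyl]cyclohex-2-ene-1-carboxylate (4-OH α, 4-methyl β, 5-silyloxy β) | C[C@@]1(O)C=C[C@@](CC)(C(=O)OC(C)(C)C)[C@@](CC)(/C=C/c2ccccc2)[C@H]1O[Si](C)(C)C(C)(C)C | intermediate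
19 | 1,1,1-trimethoxybutane | CCCC(OC)(OC)OC | starting material
20 | mixed ketene acetal of 18 (1-methoxybut-1-en-1-yl ether at the tertiary oxygen) | C[C@@]1(OC(OC)=CCC)C=C[C@@](CC)(C(=O)OC(C)(C)C)[C@@](CC)(/C=C/c2ccccc2)[C@H]1O[Si](C)(C)C(C)(C)C | intermediate (not isolated)
21 | tert-butyl 5-[(tert-butyldimethylsilyl)oxy]-1,6-diethyl-2-(1-methoxy-1-oxobutan-2-yl)-4-methyl-6-[(E)-2-phenylethenyl]cyclohex-3-ene-1-carboxylate (side chain at C2 α, H β; silyloxy β; epimers at the side-chain α-carbon) | CC1=C[C@H](C(CC)C(=O)OC)[C@@](CC)(C(=O)OC(C)(C)C)[C@@](CC)(/C=C/c2ccccc2)[C@H]1O[Si](C)(C)C(C)(C)C | intermediate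
22 | tert-butyl 1,6-diethyl-5-hydroxy-2-(1-methoxy-1-oxobutan-2-yl)-4-methyl-6-[(E)-2-phenylethenyl]cyclohex-3-ene-1-carboxylate (5-OH β) | CC1=C[C@H](C(CC)C(=O)OC)[C@@](CC)(C(=O)OC(C)(C)C)[C@@](CC)(/C=C/c2ccccc2)[C@H]1O | intermediate
23 | tert-butyl 1,6-diethyl-2-(1-methoxy-1-oxobutan-2-yl)-4-methyl-5-(2-oxopropoxy)-6-[(E)-2-phenylethenyl]cyclohex-3-ene-1-carboxylate | CC1=C[C@H](C(CC)C(=O)OC)[C@@](CC)(C(=O)OC(C)(C)C)[C@@](CC)(/C=C/c2ccccc2)[C@H]1OCC(C)=O | intermediate
24 | tert-butyl 1,6-diethyl-2-(1-methoxy-1-oxobutan-2-yl)-4-methyl-6-[(E)-2-phenylethenyl]-5-{[(1Z)-2-(trifluoromethanesulfonyloxy)prop-1-en-1-yl]oxy}cyclohex-3-ene-1-carboxylate | CC1=C[C@H](C(CC)C(=O)OC)[C@@](CC)(C(=O)OC(C)(C)C)[C@@](CC)(/C=C/c2ccccc2)[C@H]1O/C=C(/C)OS(=O)(=O)C(F)(F)F | intermediate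
25 | potassium ester enolate of 24 | CC1=C[C@H](C(CC)=C([O-])OC)[C@@](CC)(C(=O)OC(C)(C)C)[C@@](CC)(/C=C/c2ccccc2)[C@H]1O/C=C(/C)OS(=O)(=O)C(F)(F)F.[K+] | intermediate (not isolated)
26 | 5-(prop-1-yn-1-yloxy) analogue of 25 (allyl 1-propynyl ether, potassium ester enolate) | CC1=C[C@H](C(CC)=C([O-])OC)[C@@](CC)(C(=O)OC(C)(C)C)[C@@](CC)(/C=C/c2ccccc2)[C@H]1OC#CC.[K+] | intermediate (not isolated)
27 | rearranged methylketene (1-oxoprop-1-en-2-yl group β on C7a, ring alkene C6=C7, potassium ester enolate at C3) | CC(=C=O)[C@@H]1C(C)=C[C@@](/C=C/c2ccccc2)(CC)[C@](CC)(C(=O)OC(C)(C)C)[C@H]1C(CC)=C([O-])OC.[K+] | intermediate (not isolated)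
28 | potassium C1=C2 enolate of 29 | CCC1(C(=O)OC)C([O-])=C(C)[C@@H]2C(C)=C[C@@](/C=C/c3ccccc3)(CC)[C@](CC)(C(=O)OC(C)(C)C)[C@H]21.[K+] | intermediate (not isolated)
29 | 4-tert-butyl 3-methyl 3,4,5-triethyl-1,7-dimethyl-2-oxo-5-[(E)-2-phenylethenyl]-2,3,3a,4,5,7a-hexahydro-1H-indene-3,4-dicarboxylate (trans ring fusion, H-3a β, H-7a α; epimers at C1 and C3) | CCC1(C(=O)OC)C(=O)C(C)[C@@H]2C(C)=C[C@@](/C=C/c3ccccc3)(CC)[C@](CC)(C(=O)OC(C)(C)C)[C@H]21 | intermediate
30 | lithium 4-(tert-butoxycarbonyl)-3,4,5-triethyl-1,7-dimethyl-2-oxo-5-[(E)-2-phenylethenyl]-2,3,3a,4,5,7a-hexahydro-1H-indene-3-carboxylate | CCC1(C(=O)[O-])C(=O)C(C)[C@@H]2C(C)=C[C@@](/C=C/c3ccccc3)(CC)[C@](CC)(C(=O)OC(C)(C)C)[C@H]21.[Li+] | intermediate (not isolated)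
31 | tert-butyl (1S,3S,3aR,4R,5S,7aR)-3,4,5-triethyl-1,7-dimethyl-2-oxo-5-[(E)-2-phenylethenyl]-2,3,3a,4,5,7a-hexahydro-1H-indene-4-carboxylate | CC[C@@H]1C(=O)[C@@H](C)[C@@H]2C(C)=C[C@@](/C=C/c3ccccc3)(CC)[C@](CC)(C(=O)OC(C)(C)C)[C@H]21 | intermediate
32 | (1S,3S,3aR,4R,5S,7aR)-3,4,5-triethyl-1,7-dimethyl-2-oxo-5-[(E)-2-phenylethenyl]-2,3,3a,4,5,7a-hexahydro-1H-indene-4-carboxylic acid | CC[C@@H]1C(=O)[C@@H](C)[C@@H]2C(C)=C[C@@](/C=C/c3ccccc3)(CC)[C@](CC)(C(=O)O)[C@H]21 | target

**Step count and risks**

Total step count: 17. Longest linear sequence: 16 steps (steps 2 to 17 from 4, or steps 1 and 3 to 17 from 1).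

Steps most likely to fail:

Step 15 (the step with the label "Proposed new method:"; its precursor steps 13 and 14 share the risk). The base may eliminate towards the alkoxyallene in place of the alkyne, or the ketene may be intercepted intermolecularly (tert-butoxide addition, dimerisation) before ring closure. The fallback uses known chemistry, sets out from 22 and comes back at 29. Alcohol 22 is heated with trimethyl orthopropionate and catalytic propionic acid (Johnson–Claisen rearrangement, same suprafacial delivery of C1 to the β face of C7a) to give the triester tert-butyl 1,6-diethyl-2-(1-methoxy-1-oxobutan-2-yl)-3-(1-methoxy-1-oxopropan-2-yl)-4-methyl-6-[(E)-2-phenylethenyl]cyclohex-4-ene-1-carboxylate F1. Dieckmann condensation of F1 with KN(SiMe3)2 in THF then closes ring B to 29. It may give in part the regioisomeric β-keto ester 4-tert-butyl 1-methyl 3,4,5-triethyl-1,7-dimethyl-2-oxo-5-[(E)-2-phenylethenyl]-2,3,3a,4,5,7a-hexahydro-1H-indene-1,4-dicarboxylate F2, which loses its ester under the conditions of step 16 and converges on 31.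

Step 3. The cycloaddition of the tetrasubstituted dienophile may be too slow, so that the silyl dienol ether decomposes thermally and endo selectivity erodes at the temperature needed. The fallback sets out from 5 and comes back at 7. The strain-activated dienophile 3,4-diethylcyclobut-3-ene-1,2-dione F3 (from commercial diethyl squarate by two ethyllithium additions, each followed by acid-induced loss of ethanol) is combined with 5 at lower temperature to give the cis-fused adduct 2-[(tert-butyldimethylsilyl)oxy]-1,6-diethyl-3-methylbicyclo[4.2.0]oct-3-ene-7,8-dione F4. Excess mCPBA then inserts oxygen between the two carbonyl groups (Baeyer–Villiger oxidation of the 1,2-dione to the anhydride) and epoxidises the ring alkene on the convex face, giving 7.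

Step 11. The hindered tertiary allylic alcohol may ionise or dehydrate under the hot, acidic conditions before the ketene acetal forms, and the rearrangement next to the quaternary C4 may be slow. The fallback sets out from 18 and comes back at 21. Alcohol 18 is acylated (MeMgBr, then butanoyl chloride) to the butanoate tert-butyl 4-(butanoyloxy)-5-[(tert-butyldimethylsilyl)oxy]-1,6-diethyl-4-methyl-6-[(E)-2-phenylethenyl]cyclohex-2-ene-1-carboxylate F5. F5 is converted with KN(SiMe3)2 and Me3SiCl into its silyl ketene acetal and rearranged without acid (Ireland–Claisen) to the carboxylic acid 2-{6-(tert-butoxycarbonyl)-4-[(tert-butyldimethylsilyl)oxy]-5,6-diethyl-3-methyl-5-[(E)-2-phenylethenyl]cyclohex-2-en-1-yl}butanoic acid F6 after hydrolytic work-up. Me3SiCHN2 then gives methyl ester 21.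

Further compounds
F1 | step 15 | tert-butyl 1,6-diethyl-2-(1-methoxy-1-oxobutan-2-yl)-3-(1-methoxy-1-oxopropan-2-yl)-4-methyl-6-[(E)-2-phenylethenyl]cyclohex-4-ene-1-carboxylate | COC(=O)C(C)[C@@H]1C(C)=C[C@@](/C=C/c2ccccc2)(CC)[C@](CC)(C(=O)OC(C)(C)C)[C@H]1C(CC)C(=O)OC
F2 | step 15 | 4-tert-butyl 1-methyl 3,4,5-triethyl-1,7-dimethyl-2-oxo-5-[(E)-2-phenylethenyl]-2,3,3a,4,5,7a-hexahydro-1H-indene-1,4-dicarboxylate | CCC1C(=O)C(C)(C(=O)OC)[C@@H]2C(C)=C[C@@](/C=C/c3ccccc3)(CC)[C@](CC)(C(=O)OC(C)(C)C)[C@H]21
F3 | step 3 | 3,4-diethylcyclobut-3-ene-1,2-dione | CCC1=C(CC)C(=O)C1=O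
F4 | step 3 | rac-2-[(tert-butyldimethylsilyl)oxy]-1,6-diethyl-3-methylbicyclo[4.2.0]oct-3-ene-7,8-dione | CC1=CC[C@@]2(CC)C(=O)C(=O)[C@@]2(CC)[C@H]1O[Si](C)(C)C(C)(C)C
F5 | step 11 | tert-butyl 4-(butanoyloxy)-5-[(tert-butyldimethylsilyl)oxy]-1,6-diethyl-4-methyl-6-[(E)-2-phenylethenyl]cyclohex-2-ene-1-carboxylate | C[C@@]1(OC(=O)CCC)C=C[C@@](CC)(C(=O)OC(C)(C)C)[C@@](CC)(/C=C/c2ccccc2)[C@H]1O[Si](C)(C)C(C)(C)C
F6 | step 11 | 2-{6-(tert-butoxycarbonyl)-4-[(tert-butyldimethylsilyl)oxy]-5,6-diethyl-3-methyl-5-[(E)-2-phenylethenyl]cyclohex-2-en-1-yl}butanoic acid | CC1=C[C@H](C(CC)C(=O)O)[C@@](CC)(C(=O)OC(C)(C)C)[C@@](CC)(/C=C/c2ccccc2)[C@H]1O[Si](C)(C)C(C)(C)C
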